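## Structural features

The target is a 1,2-dioxolane (ring atoms O1, O2, C3, C4, C5) whose two peroxide-bearing carbons, C3 and C5, are both fully substituted and are separated by the C4 methylene. C3 (S) carries an ethyl group and an (E)-propenoic acid, C5 (R) carries an ethyl group and a (1E,4R,5E)-4-ethyl-2-methylocta-1,5-dienyl chain (C1′ to C8′), and the two ethyl groups are cis on the ring. C3 and C5 are thus 1,3-related quaternary stereocentres, whereas the third centre, C4′, is insulated from the ring by the C1′=C2′ alkene and the C3′ methylene and cannot be set by relay. The fragile elements are the O–O bond (hydrides, low-valent metals, phosphines, hydrogenation), the tertiary allylic C5–O1 bond (ionisation by acid) and the conjugated acid (conjugate addition). Neither peroxide carbon bears hydrogen, so base-induced Kornblum–DeLaMare cleavage is not available and mildly basic end-game steps are allowed. The real difficulty is to create two tetrasubstituted C–O centres of a peroxide with the cis-diethyl relationship and, at the same time, to attach a trisubstituted E alkene directly to the neopentyl-type C5, a connection that carbonyl olefination serves badly. The key step exploits two features: C3 stands at the ketone oxidation level between O2 and C4 and can therefore be the electrophilic carbon of a peroxycarbenium ion, and the unit C4–C5(Et)–C1′=C2′ is the imprint of a 2-ethyl-1,3-diene whose CH2 terminus becomes C4.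

## Logic of the disconnections

19 to 18: the acid is carried as its ethyl ester (acyl C–O bond). This keeps the last intermediates neutral and chromatographable, so that any C5 epimer can still be removed. The forward hydrolysis must spare the O–O bond and the enoate, which the absence of hydrogen on C3 and C5 makes reasonable.

18 to 17: the Cα=Cβ bond of the enoate is cut. An E-disubstituted enoate is most reliably made from an aldehyde and a stabilised phosphonate, and the cut reduces the C3 arm to a one-carbon handle. The forward step must be E-selective on a hindered, non-enolisable α-peroxy aldehyde.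

17 to 16: the formyl carbon is traced to the carbinol carbon of an acetonide-protected 1,2-diol (the glycol C–C bond is restored). A free aldehyde could not pass through the Lewis-acid step, and the oxygenated stereocentre next to C3 is needed there as the control element. The forward cleavage must not ionise the C5–O1 bond.

16 to 6 and 15: C3–C4 and C5–O1 are cut together. This divides the molecule into two halves of similar size, puts the E alkene and C4′ into 15 before the peroxide exists, and leaves only C3 and C5 to be set. The forward step demands face selectivity at C3, closure at the near allyl terminus on the correct face, chemoselectivity among three alkenes and survival of the acetonide.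

15 to 12 and 13: the central σ-bond of the diene and the C–CH3 bond on the trisubstituted alkene are cut. Syn-methylmetalation of a terminal alkyne is the most dependable source of this E geometry, and the cut leaves a simple alkyne and a four-carbon bromide. The forward step needs regioselective carbometalation with a spectator alkene and coupling with retention.

12 to 10: the terminal alkyne carbon is removed (one-carbon homologation of an ester carbonyl). This returns to an ester that a sigmatropic rearrangement can deliver. The forward step must stop the reduction at the aldehyde level.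

10 to 8 and 9: the bond between the ester CH2 and the stereocentre is cut in a [3,3] sense. A C–C stereocentre is exchanged for a carbinol centre that is easier to make enantioselectively, and the E alkene comes with it. The forward step must proceed through one chair with complete 1,3-chirality transfer.

8 to 7: the ethyl–carbinol bond is cut, leading to a commercial enal. The forward step needs enantioselective 1,2-addition to an unbranched aliphatic enal.

6 to 4: the C–OMe and C–OO bonds of the peroxyketal are traced to a C=CH2 bond. Ozonolysis in methanol is the mildest route to a methoxy hydroperoxide, and the alkene is a stable, storable precursor. The forward step needs the primary ozonide to fragment towards the substituted carbonyl oxide under neutral conditions.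

4 to 3: the methylidene carbon is removed to give the ketone. The forward olefination must be non-basic because the stereocentre is α to the carbonyl group.

3 to 1: the ethyl–carbonyl bond is cut back to a commercial chiral-pool ester. The forward acyl substitution must stop at the ketone and must not enolise the α-alkoxy centre.

## Other disconnections considered

Alternative 1: The cut removes both C–O bonds of the peroxide (C3–O2 and C5–O1) at once and traces the carbon arms on C3 and C5 to the two ends of a ring alkene. In the forward sense singlet oxygen would add across the diene termini of 1,4-diethylcyclopenta-1,3-diene A1 in a [4+2] cycloaddition to give the bicyclic endoperoxide A2, and oxidative cleavage of its C5=C6 alkene would release the meso dialdehyde A3.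
- In its favour: the bicycle enforces the cis relationship of the two ethyl groups, so on relative configuration at C3/C5 this plan is better than the chosen one, where the C5 outcome is not controlled. The cycloaddition is a long-established reaction type, which is also better than a key step that needs new methodology. The core is reached in very few operations from cheap material.
- Against it here: A1 equilibrates with its double-bond isomers by 1,5-hydrogen shifts and dimerises, so the diene that is oxygenated is not uniquely defined. A2 is a strained bicyclic peroxide of a kind that rearranges thermally and would have to be handled cold. A3 is achiral, so two identical formyl groups must be told apart enantioselectively with no stereochemical information in the substrate. The C5 chain must then be built on a neopentyl α-peroxy aldehyde by an E-selective trisubstituted olefination with an unstabilised partner, and C4′ must be brought in separately.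
- Comparison: structurally it delivers only the symmetric core; mechanistically it is the more secure ring formation; in step economy the early lead is expected to be lost in desymmetrisation and two chain extensions, whereas the chosen plan installs the whole C5 chain, its E alkene and C4′ in the ring-forming step.

Alternative 2: The cut is C5–O1, made by opening an epoxide, and both quaternary carbons are traced to enantioselective epoxidations of allylic alcohols. In the forward sense, under mild acid, the tertiary hydroperoxide of the epoxy alcohol A4 would attack the quaternary carbon of its trisubstituted epoxide in a 5-exo mode with inversion and give the dioxolane A5.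
- In its favour: the absolute configurations of C3 and C5 both come from reagent-controlled epoxidations and a stereospecific opening. On stereocontrol at the ring this is better than the chosen plan, which relies on substrate bias at C3 and has none at C5. The ring-closing reaction type has precedent.
- Against it here: the tertiary hydroperoxide of A4 must itself be installed with defined configuration, most plausibly by perhydrolysis of an epoxide at its tertiary carbon, where partial SN1 character can erode the centre. The closure must prefer the quaternary epoxide carbon over the 6-endo alternative. A5 carries two glycol arms that have to be differentiated, cleaved and extended, and the arm on C5 again needs the difficult E-trisubstituted olefination and a separate source of C4′.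
- Comparison: structurally it is strong for the ring and weak for the side chain; mechanistically it is equal or better in predictability; in step economy it is clearly longer (two epoxidations, peroxide installation, protecting-group steps, two cleavages, two olefinations), with the peroxide carried through more steps.

Alternative 3: The cut is C3–O2, formed across a six-membered carbocycle that is opened afterwards; the ring comes from Birch reduction of an arene. In the forward sense N-iodosuccinimide would activate the trisubstituted ring alkene of the trans hydroperoxy alcohol A6, and the hydroperoxide would attack the ethyl-bearing alkene carbon transannularly, anti to iodine, to give the iodo-substituted dioxabicyclooctanol A7.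
- In its favour: the transannular geometry guarantees the cis-diethyl dioxolane, again a point on which it is better than the chosen plan. Halo-peroxidation of alkenes by hydroperoxides is a known reaction class with predictable Markovnikov regiochemistry and anti addition. The starting arene is cheap.
- Against it here: A6 needs a tertiary hydroperoxide placed trans to the hydroxyl group on a ring that is obtained without absolute stereocontrol, so a resolution or an extra asymmetric step is required. After the key step the cyclohexane must be cut open between functionalised carbons in the presence of the peroxide, and both arms must then be re-elaborated, including the E-trisubstituted alkene and C4′.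
- Comparison: structurally it builds a ring that is later destroyed; mechanistically it is comparable in reliability and better in relative stereocontrol; in step economy it is expected to be the longest of the four plans.

Key step: step 8

Assumptions and remarks on the chemistry:
- SnCl4 in step 8 is treated as a promoter that the balanced equation returns unchanged; the methoxy and triethylsilyl groups of 6 leave together as Et3SiOMe.
- 5 and 6 are used as mixtures of epimers at the ketal carbon, which becomes planar on ionisation.
- All stereodescriptors were derived independently from the structures as drawn and no structural correction was needed. The dioxolane centre is 4R in 1, 2, 3, 5, 6 and 16 and 4S in 4 for the same spatial arrangement (CIP priority change only). By the polar Felkin–Anh analysis, 4R in 6 corresponds to 3S in 16.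
- Improvements to the precursor design, without changing the disconnection: the ketone is made from the configurationally robust ester 1 rather than from the polymerisation-prone aldehyde; the methylenation is non-basic; the diene is made by a one-flask carboalumination and cross-coupling; a hindered pyridine is added in step 8.

## Steps

Step 1
Reactants: 1 methyl (4R)-2,2-dimethyl-1,3-dioxolane-4-carboxylate
Product: 3 1-[(4R)-2,2-dimethyl-1,3-dioxolan-4-yl]propan-1-one, via Weinreb amide 2 (not isolated)
Conditions: MeNH(OMe)·HCl, i-PrMgCl, THF, −20 °C; then EtMgBr, −20 → 0 °C; aq. NH4Cl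
Reagents that add atoms: ethylmagnesium bromide, CC[Mg]Br
Why: Amidation of the ester by the magnesium amide, then acyl substitution of the Weinreb amide, whose chelated tetrahedral adduct stops the addition at the ketone stage. The dioxolane stereocentre is not a reacting centre, and the low temperature limits enolisation.

Step 2
Reactants: 3 1-[(4R)-2,2-dimethyl-1,3-dioxolan-4-yl]propan-1-one
Product: 4 (4S)-4-(but-1-en-2-yl)-2,2-dimethyl-1,3-dioxolane
Conditions: Cp2TiMe2, toluene/THF, 65 °C, dark
Reagents that add atoms: Cp2TiMe2, C[Ti](C)(C1C=CC=C1)C1C=CC=C1
Why: Petasis methylenation through the titanium methylidene Cp2Ti=CH2 formed on thermolysis. The reagent is non-basic, so the α-alkoxy stereocentre should not epimerise; its descriptor becomes S only through the change in CIP priorities.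

Step 3
Reactants: 4 (4S)-4-(but-1-en-2-yl)-2,2-dimethyl-1,3-dioxolane
Product: 6 triethyl({1-[(4R)-2,2-dimethyl-1,3-dioxolan-4-yl]-1-methoxypropyl}peroxy)silane (both epimers at the ketal carbon), via hydroperoxy ketal 5 (not isolated)
Conditions: O3, CH2Cl2/MeOH, NaHCO3, −78 °C; N2 purge, concentrate cold; then Et3SiCl, imidazole, DMF, 0 °C
Reagents that add atoms: ozone, [O-][O+]=O; methanol, CO; chlorotriethylsilane, CC[Si](Cl)(CC)CC
Why: Ozonolysis by the Criegee mechanism with methanol trapping: the primary ozonide of a 1,1-disubstituted alkene is expected to fragment mainly to formaldehyde and the disubstituted carbonyl oxide, which adds methanol to give 5. O-Silylation of the hydroperoxide then gives 6. The new ketal centre forms unselectively and does not matter, because it is planarised in step 8.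

Step 4
Reactants: 7 (2E)-pent-2-enal
Product: 8 (3R,4E)-hept-4-en-3-ol
Conditions: Et2Zn, (+)-3-exo-morpholinoisoborneol [(+)-MIB] (cat.), hexanes/toluene, 0 °C; aq. NH4Cl
Reagents that add atoms: diethylzinc, CC[Zn]CC
Why: Amino-alcohol-catalysed enantioselective 1,2-addition of Et2Zn to an aldehyde. The ligand enantiomer is the one that delivers ethyl to the Re face of the formyl group, which gives the R carbinol; the sense is to be confirmed by Mosher ester analysis.

Step 5
Reactants: 8 (3R,4E)-hept-4-en-3-ol; 9 triethyl orthoacetate
Product: 10 ethyl (3R,4E)-3-ethylhept-4-enoate
Conditions: EtCO2H (cat.), neat in 9, 140 °C, EtOH distilled off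
Reagents that add atoms: none
Why: Johnson–Claisen rearrangement. The mixed ketene acetal rearranges through a chair transition state with the carbinol ethyl group equatorial, so the C–O stereocentre is transferred suprafacially to C3 (R to R) and the new alkene is E.

Step 6
Reactants: 10 ethyl (3R,4E)-3-ethylhept-4-enoate
Product: 12 (4R,5E)-4-ethyloct-5-en-1-yne, via aldehyde 11 (not isolated)
Conditions: i-Bu2AlH, CH2Cl2, −78 °C; then MeOH, K2CO3, dimethyl (1-diazo-2-oxopropyl)phosphonate, −78 °C → rt
Reagents that add atoms: dimethyl (1-diazo-2-oxopropyl)phosphonate, CC(=O)C(=[N+]=[N-])P(=O)(OC)OC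
Why: Partial reduction of the ester to the aluminium hemiacetal and, after methanolysis, Ohira–Bestmann homologation of the liberated aldehyde in the same flask. The stereocentre is β to the carbonyl group and cannot epimerise.

Step 7
Reactants: 12 (4R,5E)-4-ethyloct-5-en-1-yne; 13 2-bromobut-1-ene
Product: 15 (3E,6R,7E)-2,6-diethyl-4-methyldeca-1,3,7-triene, via alkenyldimethylaluminium 14 (not isolated)
Conditions: AlMe3, Cp2ZrCl2 (cat.), CH2Cl2, 0 °C → rt; volatiles removed; then 13, Pd(PPh3)4 (cat.), ZnCl2 (cat.), THF, rt
Reagents that add atoms: trimethylaluminium, C[Al](C)C
Why: Negishi carboalumination: syn addition of Me–Al across the terminal alkyne places methyl on the internal carbon and aluminium on the terminal one, which fixes the E geometry. The alkenylaluminium is then cross-coupled with the alkenyl bromide under zerovalent palladium with ZnCl2 as transmetalation shuttle (Negishi coupling), with retention at both sp2 carbons. The internal disubstituted alkene is inert to carboalumination.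

Step 8
Reactants: 6 triethyl({1-[(4R)-2,2-dimethyl-1,3-dioxolan-4-yl]-1-methoxypropyl}peroxy)silane; 15 (3E,6R,7E)-2,6-diethyl-4-methyldeca-1,3,7-triene
Product: 16 (3S,5R)-3-[(4R)-2,2-dimethyl-1,3-dioxolan-4-yl]-3,5-diethyl-5-[(1E,4R,5E)-4-ethyl-2-methylocta-1,5-dien-1-yl]-1,2-dioxolane
Conditions: 6 (1.3 equiv), 15 (1.0 equiv), 2,6-di-tert-butyl-4-methylpyridine (0.2 equiv), CH2Cl2, −78 °C; SnCl4 (1.0 equiv) added last; aq. NaHCO3 at −78 °C
Reagents that add atoms: none
Why: Proposed new method: SnCl4 removes methoxide from 6 to give a peroxycarbenium ion (carbenium carbon = C3, stabilised by the triethylsilylperoxy oxygen); the unsubstituted CH2 terminus of the 2-ethyl-1,3-diene of 15 adds to it (C3–C4) to give a doubly tertiary allyl cation, and the silylated peroxide oxygen then captures the ethyl-bearing terminus (C5–O1) while the triethylsilyl group leaves to the methoxide. The closest known reaction type is the SnCl4- or Me3SiOTf-promoted [3+2] annulation of triethylsilylperoxy ketals with simple alkenes; the extension here is to a conjugated diene and to a stereocontrolled union of two advanced fragments. The only ring closed is the 1,2-dioxolane, in a 5-exo sense at the near allyl terminus; closure at the far, methyl-bearing terminus would need a seven-membered ring containing a cis alkene and is expected to be slower. C3 is controlled by the (4R)-dioxolanyl stereocentre: in the polar Felkin–Anh arrangement (the Cornforth arrangement predicts the same face) the ring C–O bond stands anti to the incoming nucleophile, which passes the hydrogen and not the CH2O arm, and attack on that face gives 3S. C5 is fixed in the ring closure by the face of the planar cation that the oxygen reaches; no element of the substrate enforces the cis-diethyl (5R) result, so the 5-epimer is expected alongside 16 and is to be separated by chromatography here or at 18. The E geometry of C1′=C2′ should persist because that bond keeps partial double-bond character in the allyl cation, whose rotation is expected to be slow relative to intramolecular capture at −78 °C. Chemoselectivity rests on cation stability, since only attack by the terminal CH2 generates a tertiary allyl cation and the isolated disubstituted alkene is far less nucleophilic; the acetonide is protected by the low temperature, a single equivalent of Lewis acid and the hindered pyridine that removes adventitious HCl.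

Step 9
Reactants: 16 (3S,5R)-3-[(4R)-2,2-dimethyl-1,3-dioxolan-4-yl]-3,5-diethyl-5-[(1E,4R,5E)-4-ethyl-2-methylocta-1,5-dien-1-yl]-1,2-dioxolane
Product: 17 (3S,5R)-3,5-diethyl-5-[(1E,4R,5E)-4-ethyl-2-methylocta-1,5-dien-1-yl]-1,2-dioxolane-3-carbaldehyde
Conditions: H5IO6, EtOAc, 0 °C → rt
Reagents that add atoms: none
Why: Periodic acid hydrolyses the terminal isopropylidene ketal and cleaves the liberated 1,2-diol (Malaprade glycol cleavage) in one flask. Periodate does not oxidise the alkenes or the dialkyl peroxide, and C3 bears no hydrogen and cannot epimerise.

Step 10
Reactants: 17 (3S,5R)-3,5-diethyl-5-[(1E,4R,5E)-4-ethyl-2-methylocta-1,5-dien-1-yl]-1,2-dioxolane-3-carbaldehyde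
Product: 18 ethyl (2E)-3-[(3S,5R)-3,5-diethyl-5-[(1E,4R,5E)-4-ethyl-2-methylocta-1,5-dien-1-yl]-1,2-dioxolan-3-yl]prop-2-enoate
Conditions: (EtO)2P(O)CH2CO2Et, NaH, THF, 0 °C → rt
Reagents that add atoms: triethyl phosphonoacetate, CCOC(=O)CP(=O)(OCC)OCC
Why: Horner–Wadsworth–Emmons olefination of a non-enolisable, α-branched aldehyde with a stabilised phosphonate anion, which is strongly E-selective. The di-tertiary peroxide has no α-hydrogen and should not be attacked by the soft carbanion at this temperature.

Step 11
Reactants: 18 ethyl (2E)-3-[(3S,5R)-3,5-diethyl-5-[(1E,4R,5E)-4-ethyl-2-methylocta-1,5-dien-1-yl]-1,2-dioxolan-3-yl]prop-2-enoate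
Product: 19 (2E)-3-[(3S,5R)-3,5-diethyl-5-[(1E,4R,5E)-4-ethyl-2-methylocta-1,5-dien-1-yl]-1,2-dioxolan-3-yl]prop-2-enoic acid
Conditions: LiOH, THF/MeOH/H2O, 0 °C → rt; then 1 M HCl to pH 3–4
Reagents that add atoms: lithium hydroxide, [Li+].[OH-]
Why: Saponification (acyl substitution by hydroxide). The peroxide carbons carry no hydrogen, so aqueous base should be tolerated, and no stereocentre is at risk.

## Compound list

1 | methyl (4R)-2,2-dimethyl-1,3-dioxolane-4-carboxylate | COC(=O)[C@H]1COC(C)(C)O1 | starting material
2 | (4R)-N-methoxy-N,2,2-trimethyl-1,3-dioxolane-4-carboxamide | CON(C)C(=O)[C@H]1COC(C)(C)O1 | intermediate (not isolated)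
3 | 1-[(4R)-2,2-dimethyl-1,3-dioxolan-4-yl]propan-1-one | CCC(=O)[C@H]1COC(C)(C)O1 | intermediate
4 | (4S)-4-(but-1-en-2-yl)-2,2-dimethyl-1,3-dioxolane | C=C(CC)[C@H]1COC(C)(C)O1 | intermediate
5 | (4R)-4-(1-hydroperoxy-1-methoxypropyl)-2,2-dimethyl-1,3-dioxolane (both epimers at the ketal carbon) | CCC(OC)(OO)[C@H]1COC(C)(C)O1 | intermediate (not isolated)
6 | triethyl({1-[(4R)-2,2-dimethyl-1,3-dioxolan-4-yl]-1-methoxypropyl}peroxy)silane (both epimers at the ketal carbon) | CCC(OC)(OO[Si](CC)(CC)CC)[C@H]1COC(C)(C)O1 | intermediate
7 | (2E)-pent-2-enal | CC/C=C/C=O | starting material
8 | (3R,4E)-hept-4-en-3-ol | CC[C@@H](O)/C=C/CC | intermediate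
9 | triethyl orthoacetate (1,1,1-triethoxyethane) | CC(OCC)(OCC)OCC | starting material
10 | ethyl (3R,4E)-3-ethylhept-4-enoate | CC/C=C/[C@H](CC)CC(=O)OCC | intermediate
11 | (3R,4E)-3-ethylhept-4-enal | CC/C=C/[C@H](CC)CC=O | intermediate (not isolated)
12 | (4R,5E)-4-ethyloct-5-en-1-yne | CC/C=C/[C@H](CC)CC#C | intermediate
13 | 2-bromobut-1-ene | CCC(Br)=C | starting material
14 | [(1E,4R,5E)-4-ethyl-2-methylocta-1,5-dien-1-yl]dimethylaluminium | CC/C=C/[C@H](CC)C/C(C)=C/[Al](C)C | intermediate (not isolated)
15 | (3E,6R,7E)-2,6-diethyl-4-methyldeca-1,3,7-triene | CC/C=C/[C@H](CC)C/C(C)=C/C(CC)=C | intermediate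
16 | (3S,5R)-3-[(4R)-2,2-dimethyl-1,3-dioxolan-4-yl]-3,5-diethyl-5-[(1E,4R,5E)-4-ethyl-2-methylocta-1,5-dien-1-yl]-1,2-dioxolane | CC/C=C/[C@H](CC)C/C(C)=C/[C@@]1(CC)C[C@]([C@H]2COC(C)(C)O2)(CC)OO1 | intermediate
17 | (3S,5R)-3,5-diethyl-5-[(1E,4R,5E)-4-ethyl-2-methylocta-1,5-dien-1-yl]-1,2-dioxolane-3-carbaldehyde | CC/C=C/[C@H](CC)C/C(C)=C/[C@@]1(CC)C[C@](C=O)(CC)OO1 | intermediate
18 | ethyl (2E)-3-[(3S,5R)-3,5-diethyl-5-[(1E,4R,5E)-4-ethyl-2-methylocta-1,5-dien-1-yl]-1,2-dioxolan-3-yl]prop-2-enoate | CC/C=C/[C@H](CC)C/C(C)=C/[C@@]1(CC)C[C@](/C=C/C(=O)OCC)(CC)OO1 | intermediate
19 | (2E)-3-[(3S,5R)-3,5-diethyl-5-[(1E,4R,5E)-4-ethyl-2-methylocta-1,5-dien-1-yl]-1,2-dioxolan-3-yl]prop-2-enoic acid | CC/C=C/[C@H](CC)C/C(C)=C/[C@@]1(CC)C[C@](/C=C/C(=O)O)(CC)OO1 | target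

## Step count and least certain steps

Total: 11 steps. Longest linear sequence: 8 steps (7 to 19 through steps 4 to 11); the other branch (1 to 19) is 7 steps.

Stereocentres: C4′ is set in step 4 and transferred in step 5; C3 and C5 are set in step 8; the dioxolanyl centre from 1 serves as control element and is removed in step 9.

Step 8 (key step, new method). The likely failures are processes that consume the peroxycarbenium ion before the diene captures it: a Criegee- or Hock-type 1,2-shift of the oxygenated substituent to oxygen, or ionisation of the acetonide by SnCl4. Further risks are cationic oligomerisation of the diene, poor facial discrimination at C3, indiscriminate closure at C5, and re-ionisation of the product at the tertiary allylic C5–O1 bond, which would scramble C5.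

Fallback with known chemistry, setting out from 6 and 10 and coming back at 16. The annulation is run in its established form with a non-conjugated 1,1-disubstituted alkene, tert-butyl[(2-methylidenebutyl)oxy]diphenylsilane F1 (from commercial 2-methylidenebutan-1-ol, t-BuPh2SiCl and imidazole), under the conditions of step 8, to give the silyloxymethyl dioxolane tert-butyl({(3R,5S)-5-[(4R)-2,2-dimethyl-1,3-dioxolan-4-yl]-3,5-diethyl-1,2-dioxolan-3-yl}methoxy)diphenylsilane F2. Bu4NF in THF should give the alcohol {(3R,5S)-5-[(4R)-2,2-dimethyl-1,3-dioxolan-4-yl]-3,5-diethyl-1,2-dioxolan-3-yl}methanol F3, and Dess–Martin periodinane the non-enolisable aldehyde (3R,5S)-5-[(4R)-2,2-dimethyl-1,3-dioxolan-4-yl]-3,5-diethyl-1,2-dioxolane-3-carbaldehyde F4. In parallel 10 is reduced with LiAlH4 to (3R,4E)-3-ethylhept-4-en-1-ol F5, which is converted with I2, PPh3 and imidazole into (3E,5R)-5-ethyl-7-iodohept-3-ene F6 and with PPh3 in refluxing MeCN into [(3R,4E)-3-ethylhept-4-en-1-yl]triphenylphosphonium iodide F7. Deprotonation of F7 with NaN(SiMe3)2, iodination of the ylide with I2 at −78 °C, a second deprotonation and addition of F4 (Stork–Zhao-type iodo-olefination) should give the iodoalkene (3S,5R)-3-[(4R)-2,2-dimethyl-1,3-dioxolan-4-yl]-3,5-diethyl-5-[(1Z,4R,5E)-4-ethyl-2-iodoocta-1,5-dien-1-yl]-1,2-dioxolane F8, in which iodine is cis to the ring. Negishi methylation with retention (MeZnCl, Pd(PPh3)4, THF) then gives 16. The cost is about eight operations in place of one, and the C5 epimer question remains.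

Step 3. The primary ozonide may fragment in the unwanted direction, putting the carbonyl oxide on the CH2 carbon and returning ketone 3, because the dioxygenated substituent is inductively withdrawing. Acid-promoted loss of methanol or hydrogen peroxide on concentration is a second risk. Fallback, setting out from 3 and coming back at 5: Wittig reaction of 3 with the ylide from (methoxymethyl)triphenylphosphonium chloride and NaN(SiMe3)2 at −78 °C gives the enol ether (4S)-4-(1-methoxybut-1-en-2-yl)-2,2-dimethyl-1,3-dioxolane F9 (E/Z mixture). Its ozonolysis in CH2Cl2/MeOH is directed by the alkoxy group towards methyl formate and the required carbonyl oxide, which gives 5; silylation as in step 3 gives 6. The price is a basic ylide next to the α-alkoxy stereocentre.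

Step 9. The strongly acidic oxidant may ionise the tertiary allylic C5–O1 bond (the reverse of the ring closure) before the acetonide is hydrolysed, which would epimerise C5 or open the ring. Fallback, setting out from 16 and coming back at 17: the two events are separated. Mild transketalisation (pyridinium p-toluenesulfonate, MeOH, 40 °C) gives the diol (1R)-1-{(3S,5R)-3,5-diethyl-5-[(1E,4R,5E)-4-ethyl-2-methylocta-1,5-dien-1-yl]-1,2-dioxolan-3-yl}ethane-1,2-diol F10, which is cleaved at neutral pH (NaIO4, NaHCO3, THF/H2O, 0 °C) to 17.

Step 7. The one-flask sequence may suffer from incomplete or non-regioselective carboalumination and from competing methyl transfer or homocoupling in the cross-coupling; the product is also volatile and cannot be purified at the organometallic stage. Fallback, setting out from 14 and 13 and coming back at 15: the roles of the partners are reversed. Iodinolysis of 14 (I2, THF, −30 °C) gives (1E,4R,5E)-4-ethyl-1-iodo-2-methylocta-1,5-diene F11, which can be purified. 13 is converted with t-BuLi (−78 °C) and ZnCl2 into but-1-en-2-ylzinc chloride F12. Negishi coupling of F11 with F12 (Pd(PPh3)4, THF, rt) gives 15.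

Step 4. Ethyl transfer to an unbranched aliphatic enal may be insufficiently enantioselective, and the minor enantiomer would be carried into 15 and appear as diastereomers of 16; loss of the volatile alcohol on isolation is a second risk. Fallback, setting out from 7 and coming back at 8: addition of EtMgBr gives racemic (4E)-hept-4-en-3-ol F13, MnO2 oxidation gives (4E)-hept-4-en-3-one F14, and Corey–Bakshi–Shibata reduction with the (S)-methyl oxazaborolidine catalyst and catecholborane at −78 °C, the alkenyl group acting as the large substituent, gives 8.

## Further compounds

F1 | step 8 | tert-butyl[(2-methylidenebutyl)oxy]diphenylsilane | C=C(CC)CO[Si](C(C)(C)C)(c1ccccc1)c1ccccc1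
F2 | step 8 | tert-butyl({(3R,5S)-5-[(4R)-2,2-dimethyl-1,3-dioxolan-4-yl]-3,5-diethyl-1,2-dioxolan-3-yl}methoxy)diphenylsilane | CC(C)(C)[Si](c1ccccc1)(c1ccccc1)OC[C@@]1(CC)C[C@]([C@H]2COC(C)(C)O2)(CC)OO1
F3 | step 8 | {(3R,5S)-5-[(4R)-2,2-dimethyl-1,3-dioxolan-4-yl]-3,5-diethyl-1,2-dioxolan-3-yl}methanol | OC[C@@]1(CC)C[C@]([C@H]2COC(C)(C)O2)(CC)OO1
F4 | step 8 | (3R,5S)-5-[(4R)-2,2-dimethyl-1,3-dioxolan-4-yl]-3,5-diethyl-1,2-dioxolane-3-carbaldehyde | O=C[C@@]1(CC)C[C@]([C@H]2COC(C)(C)O2)(CC)OO1
F5 | step 8 | (3R,4E)-3-ethylhept-4-en-1-ol | CC/C=C/[C@H](CC)CCO
F6 | step 8 | (3E,5R)-5-ethyl-7-iodohept-3-ene | CC/C=C/[C@H](CC)CCI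
F7 | step 8 | [(3R,4E)-3-ethylhept-4-en-1-yl]triphenylphosphonium iodide | CC/C=C/[C@H](CC)CC[P+](c1ccccc1)(c1ccccc1)c1ccccc1.[I-]
F8 | step 8 | (3S,5R)-3-[(4R)-2,2-dimethyl-1,3-dioxolan-4-yl]-3,5-diethyl-5-[(1Z,4R,5E)-4-ethyl-2-iodoocta-1,5-dien-1-yl]-1,2-dioxolane | CC/C=C/[C@H](CC)C/C(I)=C/[C@@]1(CC)C[C@]([C@H]2COC(C)(C)O2)(CC)OO1
F9 | step 3 | (4S)-4-(1-methoxybut-1-en-2-yl)-2,2-dimethyl-1,3-dioxolane (E/Z mixture) | CCC(=COC)[C@H]1COC(C)(C)O1
F10 | step 9 | (1R)-1-{(3S,5R)-3,5-diethyl-5-[(1E,4R,5E)-4-ethyl-2-methylocta-1,5-dien-1-yl]-1,2-dioxolan-3-yl}ethane-1,2-diol | CC/C=C/[C@H](CC)C/C(C)=C/[C@@]1(CC)C[C@]([C@H](O)CO)(CC)OO1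
F11 | step 7 | (1E,4R,5E)-4-ethyl-1-iodo-2-methylocta-1,5-diene | CC/C=C/[C@H](CC)C/C(C)=C/I
F12 | step 7 | but-1-en-2-ylzinc chloride | CCC(=C)[Zn]Cl
F13 | step 4 | rac-(4E)-hept-4-en-3-ol | CCC(O)/C=C/CC
F14 | step 4 | (4E)-hept-4-en-3-one | CCC(=O)/C=C/CC
A1 | alternative 1 | 1,4-diethylcyclopenta-1,3-diene | CCC1=CC=C(CC)C1
A2 | alternative 1 | (1R,4S)-1,4-diethyl-2,3-dioxabicyclo[2.2.1]hept-5-ene (meso) | CC[C@@]12OO[C@@](CC)(C=C1)C2
A3 | alternative 1 | (3R,5S)-3,5-diethyl-1,2-dioxolane-3,5-dicarbaldehyde (meso, cis) | CC[C@]1(C=O)OO[C@@](CC)(C=O)C1
A4 | alternative 2 | [(2S,3S)-3-{(2S,3R)-4-[(tert-butyldiphenylsilyl)oxy]-2-ethyl-2-hydroperoxy-3-hydroxybutyl}-3-ethyloxiran-2-yl]methanol | OC[C@@H]1O[C@@]1(CC)C[C@@](OO)(CC)[C@H](O)CO[Si](C(C)(C)C)(c1ccccc1)c1ccccc1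
A5 | alternative 2 | (1R)-2-[(tert-butyldiphenylsilyl)oxy]-1-{(3S,5R)-5-[(1S)-1,2-dihydroxyethyl]-3,5-diethyl-1,2-dioxolan-3-yl}ethan-1-ol | OC[C@H](O)[C@@]1(CC)C[C@]([C@H](O)CO[Si](C(C)(C)C)(c2ccccc2)c2ccccc2)(CC)OO1
A6 | alternative 3 | (1R,6R)-4,6-diethyl-6-hydroperoxycyclohex-3-en-1-ol (hydroxyl and hydroperoxide trans) | O[C@H]1[C@@](OO)(CC)CC(CC)=CC1
A7 | alternative 3 | (1R,2R,4S,5S)-1,5-diethyl-4-iodo-6,7-dioxabicyclo[3.2.1]octan-2-ol (hydroxyl and iodide anti to the peroxide bridge) | O[C@H]1[C@@]2(CC)C[C@]([C@@H](I)C1)(CC)OO2
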